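The readings come from a simulation with made-up constants; noise was put on by code.

- The question was which flask to put on: winter, autumn or dusk. They differ in their temperature history.

| setting | ochre | green | winter | autumn | dusk |
|---|---|---|---|---|---|
| E | 0.013 M | 0.019 M | 0.025 M | 0.025 M | 0.025 M |
| X | 0.025 M | 0.025 M | 0.0250 M | 0.0250 M | 0.0250 M |
| temperature | 6 °C | 20 °C |  | 25 °C | 0 °C |
| remark | run made earlier | run made earlier | at 0 °C until 10 h, from then on at 25 °C |  |  |
| time |  |  | 30 h | 30 h | 30 h |

| run | time / h | Z / % | E / % |
|---|---|---|---|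
| ochre | 10.0 | 1.5 | 94.5 |
| ochre | 25.0 | 5.5 | 87.8 |
| ochre | 48.0 | 12.5 | 77.6 |
| ochre | 72.0 | 18.7 | 67.1 |
| green | 2.50 | 4.5 | 95.1 |
| green | 6.00 | 9.7 | 87.8 |
| green | 12.0 | 17.9 | 73.1 |
| green | 30.0 | 34.2 | 52.4 |

(each reading ± 1 percentage point)

- the best flask by amount of Z, in percent of the E charged; "all alike" if 1.5 percentage points covers them all (winter / autumn / dusk / all alike)
- amount of Z at the end, in percent of the E charged, winter
- amount of Z at the end, in percent of the E charged, autumn
- amount of Z at the end, in percent of the E charged, dusk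

- a reading or a percentage of Z counts all its forms, free or not

- From the last green reading I took Z found over E lost, 0.718, and called it the Z share, the selectivity as read from that run. I reckoned the Z of a flask as this share times the fraction of E lost.
- The last ochre reading gave a share of 0.568, lower than green's. But ochre was both colder and charged with less E, so these readings could not separate the two.
- Read as first-order, E fell at 0.0215 h⁻¹ in green, faster than the 0.00554 h⁻¹ in ochre. I took green's pace for the hot hours as a low estimate, assuming that the charge of E mattered little.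
- At that pace and with that share, I estimated autumn at 34.2%. For winter I counted the cold 10 h as lost, which left 20.0 h and an estimate of 25.1%.
- Dusk was colder than ochre, so I took ochre's share and pace as a high estimate for dusk, 8.71%.
- My decision was to charge autumn. In my reckoning the hot hours that winter gave up cost 9.1 percentage points, more than the margin of 1.5 points. The pair to follow was Z and E lost, read together as the share.
- The forecast chose autumn: 47% for autumn (40% to 54%), 37% for winter (31% to 43%) and 4% for dusk (2.5% to 6%). Its autumn figure stood above my low estimate, and its dusk figure below my high estimate. Its verdict was “Autumn wins under either rate law.”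
- The flasks gave autumn as the best, with 43.1% of Z in autumn, 35.0% in winter and 3.75% in dusk.

    E ⇌ G (K = 1.90 × 10⁻⁴, k = 0.110 h⁻¹, Ea = 93.0 kJ mol⁻¹, ΔH = 7.00 kJ mol⁻¹)
    G ⇌ Q (K = 0.330, k = 9600 h⁻¹, Ea = 72.0 kJ mol⁻¹, ΔH = −32.0 kJ mol⁻¹)
    X + G → Z (k = 10000 M⁻¹ h⁻¹, Ea = 52.0 kJ mol⁻¹)
    X + Q → D (k = 11000 M⁻¹ h⁻¹, Ea = 54.0 kJ mol⁻¹)
    X → L (k = 1.70 × 10⁻⁴ h⁻¹, Ea = 120 kJ mol⁻¹)
    J ⇌ Z, rate k6*(cs6 - [Z]) while solid is left; crystals form when [Z] > cs6 (solubility = 4.30 mM, k = 9.10 h⁻¹)
    (constants at 25 °C)

- Green's share of 0.718 times the 58.6% of E lost in autumn gave 42.1% of Z against 43.1%, and times the 48.5% lost in winter gave 34.8% against 35.0%. Taking the fast step from G to Q as balanced at 0.330 in autumn, the step from X + G to Z took a reckoned share of 0.734 of the E lost there. The way back from Q to G is the main reason for autumn's Z: without it, autumn ended at 1.28% instead of 43.1%.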